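## Remarks on the chemistry

- Abbreviation used in names: Ar = 4-[2-(benzyloxy)-4-bromophenoxy]-3-methoxyphenyl, i.e. ring B of unit 2 carrying, through the ether oxygen, the O-benzylated and brominated ring B of unit 1.
- Assumption: 1-(2,6-dihydroxy-4-methoxyphenyl)ethan-1-one (18) is taken as a purchasable starting material; it supplies ring A of unit 1 with the 7-OMe group already differentiated.
- Correction on stereochemistry: the ring closure creates C3 next to the existing C2 centre, so the cyclization product has two stereocentres. They form without control and are destroyed at the flavonol stage; 8, 11, 12, 13 and 14 are racemic (14 a cis/trans mixture).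
- Correction on the umpolung: the two formyl groups of 13 are not equivalent as acyl anion donors. A Breslow intermediate on the aliphatic formyl carbon has the ring A aryloxy group in the β position and can expel it, so the aromatic formyl group must be the donor.
- Design of the precursor: ring A keeps electron-donating benzyl ethers, because acyl or sulfonyl groups would make that phenoxide a better leaving group. 13 is made last, by one double oxidation, and is cyclized without storage.
- The ester is α-brominated through its silyl ketene acetal, because a radical bromination would attack the benzylic CH2 of the ether.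
- The chromone partner for the cross-coupling must carry benzyl ethers on O3 and O5 (24), so that no acidic proton quenches the zinc reagent and the 3-oxygen of unit 1 arrives with the fragment.

## Structural features

The target is an achiral biflavonol: two 2-aryl-3-hydroxy-4H-chromen-4-one units whose rings B are joined by one diaryl ether oxygen running from C4' of unit 1 to C4' of unit 2. Unit 1 carries 5-OH and 7-OMe on ring A and 3'-OH on ring B, whereas unit 2 carries 5-OH and 7-OH on ring A and 3'-OMe on ring B, so the halves are similar but not identical and cannot come from a dimerization. The target has no stereocentre; the only adjacent stereocentres of the route are C2 and C3 of ring C of unit 2, which are transient. The ether oxygen lies between two ortho-oxygenated carbons and is the most hindered bond of the skeleton, so it is best made early on simple arenes. Six hydroxyl groups (two enolic 3-OH, four phenolic) must be freed at the end while two aryl methyl ethers stay, and the electron-rich rings A and the 3-hydroxy-4-pyranone units are sensitive to oxidants and strong base. The real difficulty is to bring two different rings C to the flavonol oxidation level on either side of the ether without statistical steps and without a late C3 hydroxylation. In unit 2, C3 (enol carbon) and C4 (carbonyl carbon) of ring C are neighbouring oxygenated carbons: the flavonol is the enol of a chromane-3,4-dione, which lies one two-electron oxidation above a 3-hydroxychroman-4-one, an acyloin. The key step uses this by forming the C3–C4 bond from two formyl groups, one on ring A (future C4) and one on the two-carbon arm hung on O1 (future C3), which closes ring C.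

## Logic of the disconnections

27 to 26: the six O–CH2Ph bonds are cut. One kind of protecting group on all six hydroxyls can be removed by hydrogenolysis, which leaves both OMe groups alone. The forward step must not reduce the pyranone C2=C3 bonds, so it is run under mild H2/Pd conditions.

26 to 17 and 24 (through 25): the C2–C1' bond of unit 1 is cut. This divides the molecule into two flavonoid pieces of similar size, and the chromone piece brings its 3-oxygen along, so no late oxidation of unit 1 is needed. The forward step needs a regioselective C2 metalation of 24, an aryl bromide in 17 that has survived all earlier steps, and no acidic proton in 17.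

17 to 16 to 14 (through 15): the O3–benzyl bond is cut and C3 is taken down one oxidation level. This exposes the acyloin and explains why 17 has no free OH. The forward oxidation must tolerate benzyl ethers and the aryl bromide; it erases both stereocentres.

14 to 13: the C3–C4 bond is cut (key step). The acyloin is the retron of a benzoin reaction, and ring C opens to an aryl ether carrying two formyl groups. The forward step needs umpolung of the aromatic formyl group only, ring closure in preference to intermolecular coupling, and a very mild base.

13 to 12 to 11: both formyl groups are traced to primary alcohols and then to an ester and an aldehyde. 13 is too labile to carry through several steps, and the ester level is needed for the ether-forming step. The forward sequence needs a hydride that spares the aryl bromide, neutral handling of the acid-sensitive benzylic alcohol in 12, and a non-basic oxidant.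

11 to 8 and 10: the O1–C2 ether bond is cut. An activated secondary bromide and a phenol are simple partners, and the bond forms by SN2. The forward step needs a base weak enough not to cyclize the product by aldol addition onto the ortho formyl group.

10 to 9: two O–benzyl bonds are cut. The forward step relies on the hydrogen bond of the remaining ortho OH to the formyl group to stop at the bis-ether.

8 to 6 (through 7), 6 to 5, 5 to 3 (through 4), 3 to 1 and 2: in turn the α C–Br bond, the O–benzyl bond, the C–O bond of the phenol (from a formyl group) and the diaryl ether C–O bond are cut. The formyl group of 2 first activates fluoride displacement and then becomes the 3'-oxygen, so the hindered ether is made in the first step from two commercial arenes. The bromination must be ionic because of the benzyl ether.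

24 to 23, 23 to 21 (through 22), 21 to 19 (through 20), 19 to 18: the O3–benzyl bond, the C3–O bond, the O1–C2/C2–C3 bonds of the pyranone (one carbon from a formamide acetal) and the O5–benzyl bond are cut. This leads back to an acetophenone in which the 7-OMe group is already in place. The forward steps need mono-benzylation of a symmetric diol and an epoxidation that spares ring A.

## Other disconnections considered

Alternative 1: the cut is the C2=C3 bond of ring C of unit 1, with O1–C2 traced to an aryl ester. In the forward direction a phenacyl phosphonium ylide on ring A would add to the carbonyl of the neighbouring aryl ester, made from a ring B carboxylic acid that already carries protected unit 2; loss of the phosphine oxide would give flavone A1.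
- In its favour: the two halves are joined by a plain esterification, with no organometallic reagent and no palladium. On this point it is better than the zinc-based coupling of the chosen plan. The ring closure is regiochemically unambiguous and has no β-leaving-group hazard; on convergence it is equal.
- Against it here: A1 is a flavone, one oxidation level short at C3 of unit 1. The missing oxygen would have to be introduced late, by epoxidation or C3 metalation and oxidation, next to the electron-rich 3-benzyloxypyranone of unit 2. Ester carbonyls are reluctant Wittig acceptors and need heat, and acyl transfer can compete.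
- Comparison: it solves only unit 1, so ring C of unit 2 still needs its own construction. With the phosphonium salt (two steps), the esterification, the Wittig step and the C3 oxidation it is expected to be no shorter than steps 12 to 16. The chosen plan is better on oxidation-level economy.

Alternative 2: the cut goes through ring B of unit 1 (C4'–C5' and C2'–C1'), which is built from acyclic pieces. In the forward direction an amine-catalysed Michael addition of the aryloxy-bearing carbon of ketone A2 to vinyl keto ester A3, followed by aldol condensation, would give cyclohexenone A4; dehydrogenation would then give phenol ester A5.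
- In its favour: the hindered ether C–O bond comes from an SN2 reaction of a phenoxide with an α-halo ketone. The 3'-OH/4'-OAr pattern is fixed by the annulation, and A5 has an ester and a bromide as two differentiated handles. The enamine/aldol mechanism is more predictable than a carbene umpolung, which is a point where this key step is better.
- Against it here: A3 is prone to polymerization. The Michael addition must occur at the aryloxy-bearing carbon and not at the methyl group of A2. The aromatization must spare the aryl bromide. The ring being built is available in functionalized form from commercial arenes.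
- Comparison: for the diaryl ether fragment the step count is equal (annulation plus aromatization against fluoride displacement plus Dakin oxidation). Neither ring C is addressed, so both heterocycles would still need classical acylation chemistry, and the whole route is expected to be longer.

Alternative 3: the cut goes through ring A of unit 1 (C8a–C8, C8–C7, C6–C5, C5–C4a). In the forward direction pyranone diazoketone A6 would undergo Wolff rearrangement to a vinylketene, which adds methoxyacetylene A7 in a [2+2] step; four-electron ring opening and six-electron electrocyclization would give 5-hydroxy-7-methoxyflavone ether A8.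
- In its favour: the 5-OH/7-OMe differentiation follows directly from the regiochemistry of the ketene–alkyne addition, with the 5-OH free and no protecting step. On this point it is better than the chosen plan, which depends on a pre-differentiated acetophenone and a benzyl group. The 3-oxygen is already in place, and four C–C bonds form in one operation without a transition metal.
- Against it here: A6 needs a multistep pyranone carboxylic acid and diazo chemistry. The Wolff step must be run on a photo- and heat-sensitive 3-alkoxy-4-pyranone. A7 is volatile and unstable. The ring being built is a cheap commercial pattern.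
- Comparison: A8 still carries only a masked aldehyde in place of unit 2, so ring C of unit 2 must be built afterwards on an advanced flavonol. The route is expected to be longer and riskier; it is equal only in avoiding late C3 hydroxylation of unit 1.

Key step: step 9

## Route

Step 1
Reactants: 1 methyl 2-(4-hydroxy-3-methoxyphenyl)acetate (methyl homovanillate); 2 5-bromo-2-fluorobenzaldehyde
Product: 3 methyl 2-[4-(4-bromo-2-formylphenoxy)-3-methoxyphenyl]acetate
Conditions: K2CO3, DMF, 80 °C
Reagents that add atoms: none
Why: Nucleophilic aromatic substitution (addition–elimination): the phenoxide of 1 displaces the fluoride activated by the ortho formyl group. The bromide is meta to the formyl group and not activated, and K2CO3 does not deprotonate the arylacetate CH2 to a useful extent.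

Step 2
Reactants: 3 methyl 2-[4-(4-bromo-2-formylphenoxy)-3-methoxyphenyl]acetate
Product: 5 methyl 2-[4-(4-bromo-2-hydroxyphenoxy)-3-methoxyphenyl]acetate, via aryl formate 4 (not isolated)
Conditions: mCPBA, CH2Cl2, 0 °C → rt; then K2CO3 (cat.), MeOH, rt
Reagents that add atoms: 3-chloroperoxybenzoic acid (mCPBA), OOC(=O)c1cccc(Cl)c1
Why: Baeyer–Villiger (Dakin-type) oxidation: the ortho aryloxy donor makes the ring migrate in preference to hydride and gives formate 4. Methanolysis frees the phenol, and the methyl ester is unchanged in methanol.

Step 3
Reactants: 5 methyl 2-[4-(4-bromo-2-hydroxyphenoxy)-3-methoxyphenyl]acetate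
Product: 6 methyl 2-Ar-acetate (methyl 2-{4-[2-(benzyloxy)-4-bromophenoxy]-3-methoxyphenyl}acetate)
Conditions: BnBr, K2CO3, DMF, rt
Reagents that add atoms: benzyl bromide, BrCc1ccccc1
Why: Williamson ether synthesis on the only acidic OH; the carbonate is too weak to C-alkylate the ester.

Step 4
Reactants: 6 methyl 2-Ar-acetate
Product: 8 methyl 2-bromo-2-Ar-acetate (racemic), via silyl ketene acetal 7 (not isolated)
Conditions: LiN(SiMe3)2, Me3SiCl, THF, −78 °C; then NBS, −78 → 0 °C
Reagents that add atoms: N-bromosuccinimide, O=C1CCC(=O)N1Br; chlorotrimethylsilane, C[Si](C)(C)Cl (its silyl group stays only in 7)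
Why: Electrophilic α-halogenation of an ester through its silyl ketene acetal. This ionic path spares the benzylic CH2 of the ether and the aryl bromide; the new stereocentre forms as a racemate, which is of no consequence.

Step 5
Reactants: 9 2,4,6-trihydroxybenzaldehyde
Product: 10 2,4-bis(benzyloxy)-6-hydroxybenzaldehyde
Conditions: BnBr (2.1 equiv), K2CO3, DMF, 0 °C → rt
Reagents that add atoms: benzyl bromide, BrCc1ccccc1
Why: Williamson etherification under substrate control: the 4-OH is the most acidic, and one ortho OH reacts next. The last OH is then held in a hydrogen bond to the formyl group and alkylates much more slowly.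

Step 6
Reactants: 8 methyl 2-bromo-2-Ar-acetate; 10 2,4-bis(benzyloxy)-6-hydroxybenzaldehyde
Product: 11 methyl 2-[3,5-bis(benzyloxy)-2-formylphenoxy]-2-Ar-acetate (racemic)
Conditions: K2CO3, MeCN, rt
Reagents that add atoms: none
Why: SN2 O-alkylation (Williamson) of the phenoxide by a benzylic α-bromo ester. The formyl group of the trioxygenated ring is a poor electrophile, which disfavours aldol closure of the product onto it at room temperature.

Step 7
Reactants: 11 methyl 2-[3,5-bis(benzyloxy)-2-formylphenoxy]-2-Ar-acetate
Product: 12 2-[3,5-bis(benzyloxy)-2-(hydroxymethyl)phenoxy]-2-Ar-ethan-1-ol (racemic)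
Conditions: LiBH4, THF, 0 °C → rt; neutral work-up, used crude
Reagents that add atoms: none
Why: Hydride reduction: LiBH4 should reduce the aldehyde and the activated α-aryloxy ester to the diol without touching the aryl bromide or the benzyl ethers.

Step 8
Reactants: 12 2-[3,5-bis(benzyloxy)-2-(hydroxymethyl)phenoxy]-2-Ar-ethan-1-ol
Product: 13 2,4-bis(benzyloxy)-6-(1-Ar-2-oxoethoxy)benzaldehyde (racemic)
Conditions: Dess–Martin periodinane (2.5 equiv), pyridine, CH2Cl2, 0 °C → rt; used at once
Reagents that add atoms: none
Why: Dess–Martin oxidation of both primary alcohols under buffered, non-aqueous conditions, so the enolizable α-aryl-α-aryloxy aldehyde is not exposed to strong base or acid.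

Step 9
Reactants: 13 2,4-bis(benzyloxy)-6-(1-Ar-2-oxoethoxy)benzaldehyde
Product: 14 5,7-bis(benzyloxy)-2-Ar-3-hydroxychroman-4-one (racemic; cis/trans mixture)
Conditions: 2-(pentafluorophenyl)-6,7-dihydro-5H-pyrrolo[2,1-c][1,2,4]triazol-2-ium tetrafluoroborate (20 mol%), i-Pr2NEt (20 mol%), toluene (0.02 M), 25 °C, argon
Reagents that add atoms: none
Why: The triazolylidene freed by the amine adds to the aromatic formyl group; proton transfer gives the Breslow intermediate, whose nucleophilic C4 attacks the aliphatic formyl carbon (C3) in a 6-exo-trig closure of ring C, and proton transfer with loss of the carbene gives acyloin 14. The closest known reaction type is the carbene-catalysed intramolecular crossed benzoin cyclization of 2-(2-oxoalkoxy)benzaldehydes to 3-hydroxychroman-4-ones. C3 is a new stereocentre next to C2; both can epimerize (C2 through the aldehyde enol, C3 through the enediol), the 2,3-trans isomer should predominate for steric reasons, and no control is needed because step 10 removes both centres. Ring closure must win over intermolecular benzoin coupling, which the six-membered tether and high dilution should ensure. The acyl anion must also sit on the aromatic formyl carbon, because a Breslow intermediate at C3 would have the ring A aryloxy group β to the nucleophilic carbon and could expel it. The substrate helps in that the aromatic aldehyde cannot enolize and is a poor acceptor (2,4,6-trioxygenated), while the aliphatic aldehyde is α-oxygenated, strongly electrophilic and attached to a fully substituted carbon, so it is the natural acceptor; the electron-poor N-aryl group and the weak base are chosen to keep carbene addition reversible and enolization slow. If some material closes with the opposite polarity, the isomeric 4-hydroxychroman-3-one should be oxidized to the same dione 15 in step 10.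

Step 10
Reactants: 14 5,7-bis(benzyloxy)-2-Ar-3-hydroxychroman-4-one
Product: 16 5,7-bis(benzyloxy)-2-Ar-3-hydroxy-4H-chromen-4-one, via chromane-3,4-dione 15 (not isolated)
Conditions: Dess–Martin periodinane (1.2 equiv), pyridine, CH2Cl2, rt
Reagents that add atoms: none
Why: Dess–Martin oxidation of the acyloin to the 1,2-dione 15. This should enolize spontaneously toward C2, because that creates the aromatic 4-pyranone, and it removes both stereocentres.

Step 11
Reactants: 16 5,7-bis(benzyloxy)-2-Ar-3-hydroxy-4H-chromen-4-one
Product: 17 3,5,7-tris(benzyloxy)-2-Ar-4H-chromen-4-one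
Conditions: BnBr, K2CO3, DMF, rt → 50 °C
Reagents that add atoms: benzyl bromide, BrCc1ccccc1
Why: Williamson etherification of the acidic enolic 3-OH; this removes the only proton that would quench the organozinc partner.

Step 12
Reactants: 18 1-(2,6-dihydroxy-4-methoxyphenyl)ethan-1-one
Product: 19 1-[2-(benzyloxy)-6-hydroxy-4-methoxyphenyl]ethan-1-one
Conditions: BnBr (1.05 equiv), K2CO3, acetone, reflux
Reagents that add atoms: benzyl bromide, BrCc1ccccc1
Why: Williamson mono-etherification: after the first alkylation the remaining OH is chelated to the ketone and reacts much more slowly.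

Step 13
Reactants: 19 1-[2-(benzyloxy)-6-hydroxy-4-methoxyphenyl]ethan-1-one
Product: 21 5-(benzyloxy)-7-methoxy-4H-chromen-4-one, via enaminone 20 (not isolated)
Conditions: Me2NCH(OMe)2, toluene, 100 °C; then 1 M aq. HCl, CH2Cl2, 25 → 40 °C
Reagents that add atoms: N,N-dimethylformamide dimethyl acetal, COC(OC)N(C)C
Why: Condensation of the methyl ketone with the formamide acetal gives enaminone 20. Acid then brings about conjugate addition of the phenol and loss of dimethylamine (addition–elimination), closing the pyranone.

Step 14
Reactants: 21 5-(benzyloxy)-7-methoxy-4H-chromen-4-one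
Product: 23 5-(benzyloxy)-3-hydroxy-7-methoxy-4H-chromen-4-one, via epoxide 22 (not isolated)
Conditions: dimethyldioxirane (acetone solution), CH2Cl2, 0 °C → rt; then p-TsOH·H2O (10 mol%), CH2Cl2, rt
Reagents that add atoms: dimethyldioxirane, CC1(C)OO1
Why: Dioxirane epoxidation of the enol ether-type C2=C3 bond. Acid then opens the epoxide at C2 (oxocarbenium stabilized by O1) and loss of H3 gives the 3-hydroxychromone.

Step 15
Reactants: 23 5-(benzyloxy)-3-hydroxy-7-methoxy-4H-chromen-4-one
Product: 24 3,5-bis(benzyloxy)-7-methoxy-4H-chromen-4-one
Conditions: BnBr, K2CO3, DMF, rt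
Reagents that add atoms: benzyl bromide, BrCc1ccccc1
Why: Williamson etherification of the acidic enolic OH.

Step 16
Reactants: 24 3,5-bis(benzyloxy)-7-methoxy-4H-chromen-4-one; 17 3,5,7-tris(benzyloxy)-2-Ar-4H-chromen-4-one
Product: 26 3,5-bis(benzyloxy)-2-{3-(benzyloxy)-4-[2-methoxy-4-(3,5,7-tris(benzyloxy)-4-oxo-4H-chromen-2-yl)phenoxy]phenyl}-7-methoxy-4H-chromen-4-one, via chromon-2-ylzinc chloride 25 (not isolated)
Conditions: TMPZnCl·LiCl (1.3 equiv), THF, 25 °C; then 17, Pd(OAc)2 (3 mol%), SPhos (6 mol%), THF, 50 °C
Reagents that add atoms: (2,2,6,6-tetramethylpiperidin-1-yl)zinc chloride–lithium chloride, CC1(C)CCCC(C)(C)N1[Zn]Cl.[Li+].[Cl-] (its zinc and chloride stay only in 25)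
Why: Directed zincation at C2, the only vinylic C–H of 24, acidified by O1 and the 3-alkoxy group, followed by Negishi cross-coupling. Zerovalent palladium inserts into the C–Br bond of 17, and transmetalation and reductive elimination form the C2–C1' bond; ketones and ethers tolerate the organozinc.

Step 17
Reactants: 26 hexabenzyl ether of the target
Product: 27 3,5-dihydroxy-2-{3-hydroxy-4-[2-methoxy-4-(3,5,7-trihydroxy-4-oxo-4H-chromen-2-yl)phenoxy]phenyl}-7-methoxy-4H-chromen-4-one (target)
Conditions: H2 (1 atm), 10% Pd/C, THF/MeOH, rt
Reagents that add atoms: none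
Why: Hydrogenolysis of six benzyl ethers. The aryl methyl ethers, the diaryl ether and the pyranone C2=C3 bonds should be inert at 1 atm and room temperature.

## Compound list

1 | methyl 2-(4-hydroxy-3-methoxyphenyl)acetate | COC(=O)Cc1ccc(O)c(OC)c1 | starting material
2 | 5-bromo-2-fluorobenzaldehyde | O=Cc1cc(Br)ccc1F | starting material
3 | methyl 2-[4-(4-bromo-2-formylphenoxy)-3-methoxyphenyl]acetate | COC(=O)Cc1ccc(Oc2ccc(Br)cc2C=O)c(OC)c1 | intermediate
4 | methyl 2-{4-[4-bromo-2-(formyloxy)phenoxy]-3-methoxyphenyl}acetate (formed in the flask) | COC(=O)Cc1ccc(Oc2ccc(Br)cc2OC=O)c(OC)c1 | intermediate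
5 | methyl 2-[4-(4-bromo-2-hydroxyphenoxy)-3-methoxyphenyl]acetate | COC(=O)Cc1ccc(Oc2ccc(Br)cc2O)c(OC)c1 | intermediate
6 | methyl 2-{4-[2-(benzyloxy)-4-bromophenoxy]-3-methoxyphenyl}acetate | COC(=O)Cc1ccc(Oc2ccc(Br)cc2OCc2ccccc2)c(OC)c1 | intermediate
7 | [(2-{4-[2-(benzyloxy)-4-bromophenoxy]-3-methoxyphenyl}-1-methoxyethenyl)oxy]trimethylsilane (E/Z mixture, formed in the flask) | COC(O[Si](C)(C)C)=Cc1ccc(Oc2ccc(Br)cc2OCc2ccccc2)c(OC)c1 | intermediate
8 | methyl 2-bromo-2-{4-[2-(benzyloxy)-4-bromophenoxy]-3-methoxyphenyl}acetate (racemic) | COC(=O)C(Br)c1ccc(Oc2ccc(Br)cc2OCc2ccccc2)c(OC)c1 | intermediate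
9 | 2,4,6-trihydroxybenzaldehyde | O=Cc1c(O)cc(O)cc1O | starting material
10 | 2,4-bis(benzyloxy)-6-hydroxybenzaldehyde | O=Cc1c(O)cc(OCc2ccccc2)cc1OCc1ccccc1 | intermediate
11 | methyl 2-[3,5-bis(benzyloxy)-2-formylphenoxy]-2-{4-[2-(benzyloxy)-4-bromophenoxy]-3-methoxyphenyl}acetate (racemic) | COC(=O)C(Oc1cc(OCc2ccccc2)cc(OCc2ccccc2)c1C=O)c1ccc(Oc2ccc(Br)cc2OCc2ccccc2)c(OC)c1 | intermediate
12 | 2-[3,5-bis(benzyloxy)-2-(hydroxymethyl)phenoxy]-2-{4-[2-(benzyloxy)-4-bromophenoxy]-3-methoxyphenyl}ethan-1-ol (racemic) | OCC(Oc1cc(OCc2ccccc2)cc(OCc2ccccc2)c1CO)c1ccc(Oc2ccc(Br)cc2OCc2ccccc2)c(OC)c1 | intermediate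
13 | 2,4-bis(benzyloxy)-6-(1-{4-[2-(benzyloxy)-4-bromophenoxy]-3-methoxyphenyl}-2-oxoethoxy)benzaldehyde (racemic) | O=CC(Oc1cc(OCc2ccccc2)cc(OCc2ccccc2)c1C=O)c1ccc(Oc2ccc(Br)cc2OCc2ccccc2)c(OC)c1 | intermediate
14 | 5,7-bis(benzyloxy)-2-{4-[2-(benzyloxy)-4-bromophenoxy]-3-methoxyphenyl}-3-hydroxychroman-4-one (racemic, cis/trans mixture) | O=C1c2c(OCc3ccccc3)cc(OCc3ccccc3)cc2OC(c2ccc(Oc3ccc(Br)cc3OCc3ccccc3)c(OC)c2)C1O | intermediate
15 | 5,7-bis(benzyloxy)-2-{4-[2-(benzyloxy)-4-bromophenoxy]-3-methoxyphenyl}chromane-3,4-dione (racemic, formed in the flask) | O=C1C(=O)c2c(OCc3ccccc3)cc(OCc3ccccc3)cc2OC1c1ccc(Oc2ccc(Br)cc2OCc2ccccc2)c(OC)c1 | intermediate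
16 | 5,7-bis(benzyloxy)-2-{4-[2-(benzyloxy)-4-bromophenoxy]-3-methoxyphenyl}-3-hydroxy-4H-chromen-4-one | O=c1c(O)c(-c2ccc(Oc3ccc(Br)cc3OCc3ccccc3)c(OC)c2)oc2cc(OCc3ccccc3)cc(OCc3ccccc3)c12 | intermediate
17 | 3,5,7-tris(benzyloxy)-2-{4-[2-(benzyloxy)-4-bromophenoxy]-3-methoxyphenyl}-4H-chromen-4-one | O=c1c(OCc2ccccc2)c(-c2ccc(Oc3ccc(Br)cc3OCc3ccccc3)c(OC)c2)oc2cc(OCc3ccccc3)cc(OCc3ccccc3)c12 | intermediate
18 | 1-(2,6-dihydroxy-4-methoxyphenyl)ethan-1-one | CC(=O)c1c(O)cc(OC)cc1O | starting material
19 | 1-[2-(benzyloxy)-6-hydroxy-4-methoxyphenyl]ethan-1-one | CC(=O)c1c(O)cc(OC)cc1OCc1ccccc1 | intermediate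
20 | (E)-1-[2-(benzyloxy)-6-hydroxy-4-methoxyphenyl]-3-(dimethylamino)prop-2-en-1-one (formed in the flask) | CN(C)/C=C/C(=O)c1c(O)cc(OC)cc1OCc1ccccc1 | intermediate
21 | 5-(benzyloxy)-7-methoxy-4H-chromen-4-one | COc1cc(OCc2ccccc2)c2c(=O)ccoc2c1 | intermediate
22 | 5-(benzyloxy)-2,3-epoxy-7-methoxychroman-4-one (racemic cis-fused epoxide, formed in the flask) | COc1cc(OCc2ccccc2)c2c(c1)OC1OC1C2=O | intermediate
23 | 5-(benzyloxy)-3-hydroxy-7-methoxy-4H-chromen-4-one | COc1cc(OCc2ccccc2)c2c(=O)c(O)coc2c1 | intermediate
24 | 3,5-bis(benzyloxy)-7-methoxy-4H-chromen-4-one | COc1cc(OCc2ccccc2)c2c(=O)c(OCc3ccccc3)coc2c1 | intermediate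
25 | [3,5-bis(benzyloxy)-7-methoxy-4-oxo-4H-chromen-2-yl]zinc chloride (LiCl complex, formed in the flask) | COc1cc(OCc2ccccc2)c2c(=O)c(OCc3ccccc3)c([Zn]Cl)oc2c1 | intermediate
26 | 3,5-bis(benzyloxy)-2-{3-(benzyloxy)-4-[2-methoxy-4-(3,5,7-tris(benzyloxy)-4-oxo-4H-chromen-2-yl)phenoxy]phenyl}-7-methoxy-4H-chromen-4-one | COc1cc(OCc2ccccc2)c2c(=O)c(OCc3ccccc3)c(-c3ccc(Oc4ccc(-c5oc6cc(OCc7ccccc7)cc(OCc7ccccc7)c6c(=O)c5OCc5ccccc5)cc4OC)c(OCc4ccccc4)c3)oc2c1 | intermediate
27 | 3,5-dihydroxy-2-{3-hydroxy-4-[2-methoxy-4-(3,5,7-trihydroxy-4-oxo-4H-chromen-2-yl)phenoxy]phenyl}-7-methoxy-4H-chromen-4-one | COc1cc(O)c2c(=O)c(O)c(-c3ccc(Oc4ccc(-c5oc6cc(O)cc(O)c6c(=O)c5O)cc4OC)c(O)c3)oc2c1 | target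

## Step count and least certain steps

Total step count: 17. Longest linear sequence: 12 steps (steps 1, 2, 3, 4, 6, 7, 8, 9, 10, 11, 16, 17).

Step 9 (key step). The most likely failure is fragmentation of the tether: if the carbene engages the aliphatic formyl group, the resulting Breslow intermediate can expel the ring A aryloxide. Slow carbene addition to the hindered, electron-rich aromatic formyl group and base-induced enolization or aldol reaction of the aliphatic aldehyde would make this worse. Fallback: the C3–C4 bond is made reductively instead of by umpolung. Setting out from 13, SmI2 in THF/t-BuOH at −78 °C should form the ketyl at the aromatic formyl group and couple it with the aliphatic formyl group (intramolecular pinacol coupling) to give 5,7-bis(benzyloxy)-2-{4-[2-(benzyloxy)-4-bromophenoxy]-3-methoxyphenyl}chromane-3,4-diol F1. Swern oxidation of both hydroxyls ((COCl)2, DMSO, Et3N, CH2Cl2, −78 °C) should give dione 15, which enolizes, and the route is rejoined at 16.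

Step 16. Zincation may be incomplete or may compete with metalation of ring A positions flanked by two oxygens. Oxidative addition into the electron-rich aryl bromide may be slow, which would allow protodezincation. Fallback: the roles of the partners are exchanged and boron is used. Setting out from 17, Miyaura borylation (bis(pinacolato)diboron, PdCl2(dppf), KOAc, dioxane, 80 °C) should give 3,5,7-tris(benzyloxy)-2-{4-[2-(benzyloxy)-4-(4,4,5,5-tetramethyl-1,3,2-dioxaborolan-2-yl)phenoxy]-3-methoxyphenyl}-4H-chromen-4-one F2. Setting out from 24, C2 lithiation (LiN(i-Pr)2, THF, −78 °C) and iodine quench should give 3,5-bis(benzyloxy)-2-iodo-7-methoxy-4H-chromen-4-one F3. Suzuki–Miyaura coupling of F2 with F3 (Pd(PPh3)4, K3PO4, dioxane/water, 80 °C) rejoins the route at 26.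

Step 6. The product has an acidic α-hydrogen, and its enolate may add to the ortho formyl group (aldol closure to a dihydrobenzofuranol). The bromo ester may also solvolyse before it is alkylated. Fallback: the ether is formed under neutral redox-condensation conditions. Setting out from 6, enolate hydroxylation (LiN(SiMe3)2, THF, −78 °C; then 2-(phenylsulfonyl)-3-phenyloxaziridine) should give methyl 2-{4-[2-(benzyloxy)-4-bromophenoxy]-3-methoxyphenyl}-2-hydroxyacetate F4. Mitsunobu coupling of F4 with 10 (PPh3, diisopropyl azodicarboxylate, THF, 0 °C → rt) rejoins the route at 11.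

Step 14. The dioxirane may oxidize the electron-rich ring A or benzylic positions, the electron-poor C2=C3 bond may epoxidize incompletely, and the epoxide may be opened by water instead of rearranging. Fallback: the 3-oxygen is introduced through a formyl group. Setting out from 19, Vilsmeier–Haack reaction (POCl3, DMF, 0 → 50 °C) should give 5-(benzyloxy)-7-methoxy-4-oxo-4H-chromene-3-carbaldehyde F5. Baeyer–Villiger oxidation (mCPBA, CH2Cl2) should give 5-(benzyloxy)-7-methoxy-4-oxo-4H-chromen-3-yl formate F6, and methanolysis (K2CO3 cat., MeOH) rejoins the route at 23.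

Step 5. Alkylation may run on to the tribenzyl ether, and the phloroglucinol nucleus may be C-benzylated, which would lower the selectivity. Fallback: protect fully, then remove one group under chelation control. Setting out from 9, exhaustive benzylation (BnBr in excess, K2CO3, DMF, 60 °C) should give 2,4,6-tris(benzyloxy)benzaldehyde F7. MgBr2·OEt2 in toluene/Et2O should cleave only one benzyl ether ortho to the formyl group, and the route is rejoined at 10.

## Further compounds

F1 | step 9 | 5,7-bis(benzyloxy)-2-{4-[2-(benzyloxy)-4-bromophenoxy]-3-methoxyphenyl}chromane-3,4-diol (racemic diastereomer mixture) | OC1c2c(OCc3ccccc3)cc(OCc3ccccc3)cc2OC(c2ccc(Oc3ccc(Br)cc3OCc3ccccc3)c(OC)c2)C1O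
F2 | step 16 | 3,5,7-tris(benzyloxy)-2-{4-[2-(benzyloxy)-4-(4,4,5,5-tetramethyl-1,3,2-dioxaborolan-2-yl)phenoxy]-3-methoxyphenyl}-4H-chromen-4-one | O=c1c(OCc2ccccc2)c(-c2ccc(Oc3ccc(B4OC(C)(C)C(C)(C)O4)cc3OCc3ccccc3)c(OC)c2)oc2cc(OCc3ccccc3)cc(OCc3ccccc3)c12
F3 | step 16 | 3,5-bis(benzyloxy)-2-iodo-7-methoxy-4H-chromen-4-one | COc1cc(OCc2ccccc2)c2c(=O)c(OCc3ccccc3)c(I)oc2c1
F4 | step 6 | methyl 2-{4-[2-(benzyloxy)-4-bromophenoxy]-3-methoxyphenyl}-2-hydroxyacetate (racemic) | COC(=O)C(O)c1ccc(Oc2ccc(Br)cc2OCc2ccccc2)c(OC)c1
F5 | step 14 | 5-(benzyloxy)-7-methoxy-4-oxo-4H-chromene-3-carbaldehyde | COc1cc(OCc2ccccc2)c2c(=O)c(C=O)coc2c1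
F6 | step 14 | 5-(benzyloxy)-7-methoxy-4-oxo-4H-chromen-3-yl formate | COc1cc(OCc2ccccc2)c2c(=O)c(OC=O)coc2c1
F7 | step 5 | 2,4,6-tris(benzyloxy)benzaldehyde | O=Cc1c(OCc2ccccc2)cc(OCc2ccccc2)cc1OCc1ccccc1
A1 | alternative 1 | 5-(benzyloxy)-2-{3-(benzyloxy)-4-[2-methoxy-4-(3,5,7-tris(benzyloxy)-4-oxo-4H-chromen-2-yl)phenoxy]phenyl}-7-methoxy-4H-chromen-4-one | COc1cc(OCc2ccccc2)c2c(=O)cc(-c3ccc(Oc4ccc(-c5oc6cc(OCc7ccccc7)cc(OCc7ccccc7)c6c(=O)c5OCc5ccccc5)cc4OC)c(OCc4ccccc4)c3)oc2c1
A2 | alternative 2 | 1-(4-bromo-2-methoxyphenoxy)propan-2-one | CC(=O)COc1ccc(Br)cc1OC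
A3 | alternative 2 | ethyl 2-oxobut-3-enoate | CCOC(=O)C(=O)C=C
A4 | alternative 2 | ethyl 4-(4-bromo-2-methoxyphenoxy)-3-oxocyclohex-1-ene-1-carboxylate (racemic) | CCOC(=O)C1=CC(=O)C(Oc2ccc(Br)cc2OC)CC1
A5 | alternative 2 | ethyl 4-(4-bromo-2-methoxyphenoxy)-3-hydroxybenzoate | CCOC(=O)c1ccc(Oc2ccc(Br)cc2OC)c(O)c1
A6 | alternative 3 | 3-(benzyloxy)-2-{3-(benzyloxy)-4-[4-(1,3-dioxolan-2-yl)-2-methoxyphenoxy]phenyl}-6-(2-diazoacetyl)-4H-pyran-4-one | [N-]=[N+]=CC(=O)c1cc(=O)c(OCc2ccccc2)c(-c2ccc(Oc3ccc(C4OCCO4)cc3OC)c(OCc3ccccc3)c2)o1
A7 | alternative 3 | methoxyacetylene | COC#C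
A8 | alternative 3 | 3-(benzyloxy)-2-{3-(benzyloxy)-4-[4-(1,3-dioxolan-2-yl)-2-methoxyphenoxy]phenyl}-5-hydroxy-7-methoxy-4H-chromen-4-one | COc1cc(O)c2c(=O)c(OCc3ccccc3)c(-c3ccc(Oc4ccc(C5OCCO5)cc4OC)c(OCc4ccccc4)c3)oc2c1
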